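The cyclohexane ring of the side chain is cut between C1′, the tertiary carbinol on pyridone C5, and C2′, the epoxide carbon: both bear oxygen and are therefore carbonyl carbons in the precursor, while the cis oxygens at C3′/C4′ are those of L‑erythrose. One samarium diiodide pinacol cyclisation joins the aryl‑ketone carbon and the aldehyde carbon of an open‑chain 6‑pyridyl‑6‑oxohexanal 2,3‑acetonide, closing the ring and setting C1′ and C2′ as a cis‑diol trans to O3′. Mesylation and epoxide closure, C3 lithiation and acylation with a cis‑decalin aldehyde made by a quinone Diels–Alder reaction, and final N‑hydroxylation complete fischerin.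

Key step: step 8

Remark: the target was read as a cis‑fused (1R,2S,4aR,8aR)‑decalin with the acyl group trans to both neighbours, the epoxide syn to the C4′ hydroxyl and anti to the C1′ hydroxyl; compounds 11, 12 and 35 were checked against it centre by centre.
Remark: the pyridine oxygens are carried as 2‑(trimethylsilyl)ethyl ethers, which direct C3 lithiation and leave with fluoride, so neither hydrogenolysis nor acid is needed once the decalin alkene and the epoxide are present.
Remark: the (S)‑oxazaborolidinium catalyst of step 12 is assumed to give the 4aS,8aR adduct; if its facial sense is the opposite, its enantiomer is used and nothing else changes.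
Remark: lactols 2 and 4 are anomeric mixtures, and C1 of 26–28 and the carbinol carbon of 31 are epimeric mixtures; these centres are left undefined in the SMILES.

Step 1
Reactants: 1 L‑arabinose
Product: 2 3,4‑O‑isopropylidene‑L‑arabinopyranose
Conditions: Me2C(OMe)2, p‑TsOH (cat.), DMF, rt
Reagents that add atoms: 2,2‑dimethoxypropane, COC(C)(C)OC
Why: Acid‑catalysed transacetalisation (acetonide formation) takes the only cis‑vicinal diol of the pyranose, O3/O4, and creates no stereocentre.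

Step 2
Reactants: 2 3,4‑O‑isopropylidene‑L‑arabinopyranose
Product: 4 2,3‑O‑isopropylidene‑L‑erythrose (lactol), via erythrose 4‑O‑formate 3 (not isolated)
Conditions: NaIO4, H2O, 0 °C → rt; then Na2CO3
Reagents that add atoms: none
Why: Malaprade glycol cleavage of the free C1/C2 hydroxy‑hemiacetal pair excises C1 as a formate that carbonate hydrolyses, and the two retained centres (arabinose C3/C4) are not touched.

Step 3
Reactants: 4 2,3‑O‑isopropylidene‑L‑erythrose (lactol)
Product: 5 (E)‑N‑methoxy‑N‑methyl enamide of the chain‑extended erythrose acetonide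
Conditions: Ph3P=CHC(O)N(OMe)Me, PhCO2H (cat.), toluene, 80 °C
Reagents that add atoms: N‑methoxy‑N‑methyl‑2‑(triphenylphosphoranylidene)acetamide, CON(C)C(=O)C=P(c1ccccc1)(c1ccccc1)c1ccccc1
Why: Wittig olefination of the lactol through its open hydroxy‑aldehyde form with a stabilised ylide should give the (E)‑enamide, a poor Michael acceptor that resists oxa‑Michael closure by the freed C4 hydroxyl.

Step 4
Reactants: 5 (E)‑N‑methoxy‑N‑methyl enamide
Product: 6 3‑[(4R,5S)‑5‑(hydroxymethyl)‑2,2‑dimethyl‑1,3‑dioxolan‑4‑yl]‑N‑methoxy‑N‑methylpropanamide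
Conditions: H2 (1 atm), 10% Pd/C, EtOAc, rt
Reagents that add atoms: none
Why: Heterogeneous catalytic hydrogenation saturates the conjugated C=C while the N–OMe bond, acetonide and alcohol are inert, and no pyridyl ether is present yet.

Step 5
Reactants: 7 5‑bromo‑2,4‑dichloropyridine
Product: 8 5‑bromo‑2,4‑bis[2‑(trimethylsilyl)ethoxy]pyridine
Conditions: Me3SiCH2CH2OH, NaH, THF, 0 → 60 °C
Reagents that add atoms: 2‑(trimethylsilyl)ethanol, C[Si](C)(C)CCO
Why: Twofold nucleophilic aromatic substitution (addition–elimination) replaces the 4‑ and 2‑chlorides, both activated by the ring nitrogen, while the 5‑bromide (β to nitrogen) stays.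

Step 6
Reactants: 8 5‑bromo‑2,4‑bis[2‑(trimethylsilyl)ethoxy]pyridine; 6 hydroxy N‑methoxy‑N‑methylamide
Product: 10 1‑{4,6‑bis[2‑(trimethylsilyl)ethoxy]pyridin‑3‑yl}‑3‑[(4R,5S)‑5‑(hydroxymethyl)‑2,2‑dimethyl‑1,3‑dioxolan‑4‑yl]propan‑1‑one, via aryllithium 9 (not isolated)
Conditions: 8, n‑BuLi, THF, −78 °C; then 6 pre‑treated with LiHMDS (1 equiv), −78 → −20 °C; H2O
Reagents that add atoms: none
Why: Bromine–lithium exchange followed by Weinreb ketone synthesis, in which the chelated tetrahedral adduct stops at the ketone and the lithium alkoxide of 6 is a spectator.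

Step 7
Reactants: 10 hydroxy ketone
Product: 11 (4R,5R)‑5‑(3‑{4,6‑bis[2‑(trimethylsilyl)ethoxy]pyridin‑3‑yl}‑3‑oxopropyl)‑2,2‑dimethyl‑1,3‑dioxolane‑4‑carbaldehyde
Conditions: Dess–Martin periodinane, CH2Cl2, 0 °C → rt; used crude
Reagents that add atoms: none
Why: Dess–Martin oxidation of the primary alcohol under non‑basic conditions should preserve the epimerisable α‑alkoxy aldehyde centre (future C3′) and leave the aryl ketone alone.

Step 8
Reactants: 11 keto‑aldehyde
Product: 12 (1S,2S,3S,4R)‑1‑{4,6‑bis[2‑(trimethylsilyl)ethoxy]pyridin‑3‑yl}‑3,4‑O‑isopropylidenecyclohexane‑1,2,3,4‑tetrol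
Conditions: SmI2 (2.5 equiv), t‑BuOH (2 equiv), THF (0.01 M), −78 → −20 °C
Reagents that add atoms: none
Why: Single‑electron transfer to the more easily reduced aryl ketone gives a samarium(III) ketyl at C1′ that adds to the aldehyde carbon C2′, and a second electron plus protonation deliver the diol. The closest known reaction type is the SmI2 pinacol cyclisation of carbohydrate‑derived 1,6‑dicarbonyl compounds to cis‑cyclohexane‑1,2‑diols. The cyclohexane ring closes in the 6‑exo‑trig mode, the ketyl carbon attacking the C=O whose oxygen stays outside the ring. C1′ and C2′ are set cis to each other because one samarium bridges both oxygens in the cyclic transition state; C2′–O is set trans to C3′–O because the metal‑bound aldehyde oxygen avoids the neighbouring oxygen of the cis‑fused acetonide, which also fixes C1′ relative to the L‑erythrose centres. The step needs reduction of the ketone before the aldehyde and ring closure faster than simple reduction or dimerisation, which the lower reduction potential of the aryl ketone, high dilution, low temperature and the absence of HMPA should secure.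

Step 9
Reactants: 12 cis‑diol acetonide
Product: 13 2′‑O‑methanesulfonate of 12
Conditions: MsCl, Et3N, CH2Cl2, 0 °C
Reagents that add atoms: methanesulfonyl chloride, CS(=O)(=O)Cl
Why: Sulfonylation via sulfene takes only the secondary C2′ hydroxyl, since the C1′ carbinol is tertiary and O3′/O4′ are locked in the acetonide.

Step 10
Reactants: 13 mesylate acetonide
Product: 15 (1R,2S,5R,6R)‑2‑{4,6‑bis[2‑(trimethylsilyl)ethoxy]pyridin‑3‑yl}‑7‑oxabicyclo[4.1.0]heptane‑2,5‑diol, via triol mesylate 14 (not isolated)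
Conditions: AcOH–H2O (4:1), 45 °C; evaporate; K2CO3, MeOH, 0 °C → rt
Reagents that add atoms: none
Why: Acetal hydrolysis frees O3′ and O4′, then an intramolecular Williamson closure (SN2, 3‑exo‑tet) by O3′, which is trans to the mesylate, inverts C2′ and places the epoxide syn to the C4′ hydroxyl; the cis C1′ hydroxyl cannot displace the mesylate.

Step 11
Reactants: 15 epoxy diol
Product: 16 bis(triethylsilyl) ether of 15 (C1′‑OTES and C4′‑OTES)
Conditions: TESOTf, 2,6‑lutidine, CH2Cl2, −78 → 0 °C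
Reagents that add atoms: triethylsilyl trifluoromethanesulfonate, CC[Si](CC)(CC)OS(=O)(=O)C(F)(F)F
Why: Silylation with a silyl triflate and a hindered base is strong enough for the tertiary C1′ hydroxyl as well as the secondary C4′ hydroxyl and is tolerated by the epoxide at low temperature.

Step 12
Reactants: 17 2‑methyl‑1,4‑benzoquinone; 18 1,3‑butadiene
Product: 19 (4aS,8aR)‑2‑methyl‑4a,5,8,8a‑tetrahydronaphthalene‑1,4‑dione
Conditions: (S)‑B‑o‑tolyl diphenylprolinol oxazaborolidine·HNTf2 (20 mol%), CH2Cl2, −78 °C; used at once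
Reagents that add atoms: none
Why: Chiral oxazaborolidinium‑catalysed Diels–Alder reaction at the unsubstituted C5=C6 bond of the quinone, in which suprafacial addition gives the cis ring fusion and the catalyst selects the quinone face that sets C4a/C8a.

Step 13
Reactants: 19 cis‑enedione
Product: 20 (4S,4aS,8aR)‑4‑hydroxy‑2‑methyl‑4a,5,8,8a‑tetrahydronaphthalen‑1(4H)‑one
Conditions: NaBH4, CeCl3·7H2O, MeOH, −78 °C
Reagents that add atoms: none
Why: Luche 1,2‑reduction should take the less hindered C4 carbonyl (remote from the methyl group) with hydride arriving on the convex face of the cis‑fused bicycle, so that the C4 hydroxyl ends on the concave face.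

Step 14
Reactants: 20 hydroxy enone
Product: 21 (4S,4aS,8aR)‑4‑hydroxy‑2‑methyl‑4a,5,6,7,8,8a‑hexahydronaphthalen‑1(4H)‑one
Conditions: H2 (1 atm), RhCl(PPh3)3 (5 mol%), benzene–EtOH, rt
Reagents that add atoms: none
Why: Homogeneous rhodium‑catalysed hydrogenation reduces the unhindered disubstituted C6=C7 bond and leaves the trisubstituted conjugated C2=C3 bond.

Step 15
Reactants: 21 γ‑hydroxy enone
Product: 24 (2S,4aR,8aR)‑2‑methyl‑4a,5,6,7,8,8a‑hexahydronaphthalen‑1(2H)‑one, via allylic sulfonylhydrazine 22 (not isolated), via allylic diazene 23 (not isolated)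
Conditions: 2‑NO2C6H4SO2NHNH2, PPh3, DEAD, THF, −30 °C → rt
Reagents that add atoms: none
Why: Reductive 1,3‑transposition of an allylic alcohol: Mitsunobu displacement inverts C4, loss of sulfinic acid gives the monoalkyl diazene, and its retro‑ene loss of N2 delivers hydrogen to C2 on the convex face, moving the double bond to C3=C4 and setting the C2 methyl cis to the ring‑B carbons.

Step 16
Reactants: 24 β,γ‑unsaturated ketone
Product: 25 (2S,4aR,8aR)‑2‑methyl‑1‑methylidene‑1,2,4a,5,6,7,8,8a‑octahydronaphthalene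
Conditions: Zn, CH2Br2, TiCl4, THF–CH2Cl2, 0 °C → rt
Reagents that add atoms: dibromomethane, BrCBr
Why: Takai–Lombardo methylenation is not basic, so the hindered ketone should be converted without epimerising C2 or C8a and without moving the double bond into conjugation.

Step 17
Reactants: 25 exocyclic alkene
Product: 27 [(2S,4aR,8aR)‑2‑methyl‑1,2,4a,5,6,7,8,8a‑octahydronaphthalen‑1‑yl]methanol (C1 epimers), via B‑alkyl‑9‑BBN 26 (not isolated)
Conditions: 9‑BBN, THF, 0 °C → rt; then NaOH, H2O2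
Reagents that add atoms: hydrogen peroxide, OO
Why: Anti‑Markovnikov hydroboration–oxidation with a bulky borane selects the 1,1‑disubstituted exocyclic alkene over the ring alkene; the C1 configuration formed here is not relied on and is corrected in step 19.

Step 18
Reactants: 27 primary alcohol
Product: 28 (2S,4aR,8aR)‑2‑methyl‑1,2,4a,5,6,7,8,8a‑octahydronaphthalene‑1‑carbaldehyde (C1 epimers)
Conditions: Dess–Martin periodinane, CH2Cl2, rt
Reagents that add atoms: none
Why: Dess–Martin oxidation gives the aldehyde without touching the ring alkene.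

Step 19
Reactants: 28 aldehyde (C1 epimers)
Product: 29 (1R,2S,4aR,8aR)‑2‑methyl‑1,2,4a,5,6,7,8,8a‑octahydronaphthalene‑1‑carbaldehyde
Conditions: DBU (0.2 equiv), CH2Cl2, rt
Reagents that add atoms: none
Why: Base‑mediated epimerisation through the enolate equilibrates the only enolisable centre, C1, to the isomer with the formyl group trans to both the C2 methyl and C8, which is all‑equatorial on ring A.

Step 20
Reactants: 16 bis‑silyl epoxide; 29 decalin aldehyde
Product: 31 carbinol from C3 of the pyridine and the decalin aldehyde (carbinol epimers), via 3‑lithiopyridine 30 (not isolated)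
Conditions: 16, n‑BuLi, THF, −78 → −40 °C; then 29, −78 °C; H2O
Reagents that add atoms: none
Why: Directed ortho‑metalation at C3, the position flanked by both alkoxy groups, followed by 1,2‑addition to the aldehyde; the carbinol centre forms unselectively and is removed in step 21.

Step 21
Reactants: 31 carbinol
Product: 32 3‑[(1R,2S,4aR,8aR)‑2‑methyl‑octahydronaphthalene‑1‑carbonyl] derivative of 16
Conditions: Dess–Martin periodinane, CH2Cl2, rt
Reagents that add atoms: none
Why: Dess–Martin oxidation converts both carbinol epimers into one aryl ketone, and C1 of the decalin, now α to the ketone, keeps its thermodynamically preferred configuration.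

Step 22
Reactants: 32 fully protected ketone
Product: 33 N‑deoxyfischerin (4‑hydroxy‑2‑pyridone with free C1′ and C4′ hydroxyls)
Conditions: TBAF, THF, 0 °C → rt
Reagents that add atoms: none
Why: Fluoride attacks silicon, so the two 2‑silylethyl ethers fragment with loss of ethene to the 4‑hydroxy‑2‑pyridone and both triethylsilyl ethers are cleaved, under conditions that should leave epoxide and alkene intact.

Step 23
Reactants: 33 N‑deoxyfischerin
Product: 35 fischerin, via persilylated pyridone 34 (not isolated)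
Conditions: BSA, CH2Cl2, rt; MoO5·py·HMPA, 0 °C → rt; aq. Na4EDTA, then citric acid, MeOH
Reagents that add atoms: oxodiperoxymolybdenum(pyridine)(hexamethylphosphoric triamide), O=[Mo]12(OO1)OO2.c1ccncc1.CN(C)P(=O)(N(C)C)N(C)C
Why: N‑Hydroxylation of a silylated 2‑pyridone: the transient 2‑silyloxypyridine is oxidised at nitrogen by the peroxomolybdenum reagent, and hydrolysis gives the 1‑hydroxy‑2‑pyridone and returns the other silylated oxygens.

Compound list
1 | L‑arabinose | O=C[C@H](O)[C@@H](O)[C@@H](O)CO | starting material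
2 | 3,4‑O‑isopropylidene‑L‑arabinopyranose (anomers) | OC1OC[C@@H]2OC(C)(C)O[C@@H]2[C@H]1O | intermediate
3 | 4‑O‑formyl‑2,3‑O‑isopropylidene‑L‑erythrose | O=C[C@H]1OC(C)(C)O[C@H]1COC=O | intermediate
4 | 2,3‑O‑isopropylidene‑L‑erythrofuranose (lactol, anomers) | OC1OC[C@@H]2OC(C)(C)O[C@H]12 | intermediate
5 | (2E)‑3‑[(4R,5S)‑5‑(hydroxymethyl)‑2,2‑dimethyl‑1,3‑dioxolan‑4‑yl]‑N‑methoxy‑N‑methylprop‑2‑enamide | CON(C)C(=O)/C=C/[C@H]1OC(C)(C)O[C@H]1CO | intermediate
6 | 3‑[(4R,5S)‑5‑(hydroxymethyl)‑2,2‑dimethyl‑1,3‑dioxolan‑4‑yl]‑N‑methoxy‑N‑methylpropanamide | CON(C)C(=O)CC[C@H]1OC(C)(C)O[C@H]1CO | intermediate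
7 | 5‑bromo‑2,4‑dichloropyridine | Clc1cc(Cl)c(Br)cn1 | starting material
8 | 5‑bromo‑2,4‑bis[2‑(trimethylsilyl)ethoxy]pyridine | C[Si](C)(C)CCOc1cc(OCC[Si](C)(C)C)c(Br)cn1 | intermediate
9 | {4,6‑bis[2‑(trimethylsilyl)ethoxy]pyridin‑3‑yl}lithium | C[Si](C)(C)CCOc1cc(OCC[Si](C)(C)C)c([Li])cn1 | intermediate
10 | 1‑{4,6‑bis[2‑(trimethylsilyl)ethoxy]pyridin‑3‑yl}‑3‑[(4R,5S)‑5‑(hydroxymethyl)‑2,2‑dimethyl‑1,3‑dioxolan‑4‑yl]propan‑1‑one | C[Si](C)(C)CCOc1cc(OCC[Si](C)(C)C)c(cn1)C(=O)CC[C@H]1OC(C)(C)O[C@H]1CO | intermediate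
11 | (4R,5R)‑5‑(3‑{4,6‑bis[2‑(trimethylsilyl)ethoxy]pyridin‑3‑yl}‑3‑oxopropyl)‑2,2‑dimethyl‑1,3‑dioxolane‑4‑carbaldehyde | C[Si](C)(C)CCOc1cc(OCC[Si](C)(C)C)c(cn1)C(=O)CC[C@H]1OC(C)(C)O[C@H]1C=O | intermediate
12 | (1S,2S,3S,4R)‑1‑{4,6‑bis[2‑(trimethylsilyl)ethoxy]pyridin‑3‑yl}‑3,4‑O‑isopropylidenecyclohexane‑1,2,3,4‑tetrol | C[Si](C)(C)CCOc1cc(OCC[Si](C)(C)C)c(cn1)[C@@]1(O)CC[C@H]2OC(C)(C)O[C@H]2[C@@H]1O | intermediate
13 | 2′‑O‑methanesulfonate of 12 | C[Si](C)(C)CCOc1cc(OCC[Si](C)(C)C)c(cn1)[C@@]1(O)CC[C@H]2OC(C)(C)O[C@H]2[C@@H]1OS(C)(=O)=O | intermediate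
14 | 1‑aryl‑cyclohexane‑1,2,3,4‑tetrol 2‑methanesulfonate (13 without the acetonide) | C[Si](C)(C)CCOc1cc(OCC[Si](C)(C)C)c(cn1)[C@@]1(O)CC[C@@H](O)[C@@H](O)[C@@H]1OS(C)(=O)=O | intermediate
15 | (1R,2S,5R,6R)‑2‑{4,6‑bis[2‑(trimethylsilyl)ethoxy]pyridin‑3‑yl}‑7‑oxabicyclo[4.1.0]heptane‑2,5‑diol | C[Si](C)(C)CCOc1cc(OCC[Si](C)(C)C)c(cn1)[C@@]1(O)CC[C@@H](O)[C@H]2O[C@H]21 | intermediate
16 | 2,5‑bis(triethylsilyl) ether of 15 | C[Si](C)(C)CCOc1cc(OCC[Si](C)(C)C)c(cn1)[C@@]1(O[Si](CC)(CC)CC)CC[C@@H](O[Si](CC)(CC)CC)[C@H]2O[C@H]21 | intermediate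
17 | 2‑methyl‑1,4‑benzoquinone | CC1=CC(=O)C=CC1=O | starting material
18 | 1,3‑butadiene | C=CC=C | starting material
19 | (4aS,8aR)‑2‑methyl‑4a,5,8,8a‑tetrahydronaphthalene‑1,4‑dione | CC1=CC(=O)[C@H]2CC=CC[C@H]2C1=O | intermediate
20 | (4S,4aS,8aR)‑4‑hydroxy‑2‑methyl‑4a,5,8,8a‑tetrahydronaphthalen‑1(4H)‑one | CC1=C[C@@H](O)[C@H]2CC=CC[C@H]2C1=O | intermediate
21 | (4S,4aS,8aR)‑4‑hydroxy‑2‑methyl‑4a,5,6,7,8,8a‑hexahydronaphthalen‑1(4H)‑one | CC1=C[C@@H](O)[C@H]2CCCC[C@H]2C1=O | intermediate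
22 | N‑(2‑nitrobenzenesulfonyl)hydrazine at C4 of the enone (C4 inverted) | CC1=C[C@H](N(N)S(=O)(=O)c3ccccc3[N+](=O)[O-])[C@H]2CCCC[C@H]2C1=O | intermediate
23 | allylic diazene at C4 of the enone | CC1=C[C@H](N=N)[C@H]2CCCC[C@H]2C1=O | intermediate
24 | (2S,4aR,8aR)‑2‑methyl‑4a,5,6,7,8,8a‑hexahydronaphthalen‑1(2H)‑one | C[C@H]1C=C[C@H]2CCCC[C@H]2C1=O | intermediate
25 | (2S,4aR,8aR)‑2‑methyl‑1‑methylidene‑1,2,4a,5,6,7,8,8a‑octahydronaphthalene | C[C@H]1C=C[C@H]2CCCC[C@H]2C1=C | intermediate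
26 | 9‑{[(2S,4aR,8aR)‑2‑methyl‑octahydronaphthalen‑1‑yl]methyl}‑9‑borabicyclo[3.3.1]nonane (C1 epimers) | C[C@H]1C=C[C@H]2CCCC[C@H]2C1CB1C2CCCC1CCC2 | intermediate
27 | [(2S,4aR,8aR)‑2‑methyl‑1,2,4a,5,6,7,8,8a‑octahydronaphthalen‑1‑yl]methanol (C1 epimers) | C[C@H]1C=C[C@H]2CCCC[C@H]2C1CO | intermediate
28 | (2S,4aR,8aR)‑2‑methyl‑1,2,4a,5,6,7,8,8a‑octahydronaphthalene‑1‑carbaldehyde (C1 epimers) | C[C@H]1C=C[C@H]2CCCC[C@H]2C1C=O | intermediate
29 | (1R,2S,4aR,8aR)‑2‑methyl‑1,2,4a,5,6,7,8,8a‑octahydronaphthalene‑1‑carbaldehyde | C[C@H]1C=C[C@H]2CCCC[C@H]2[C@@H]1C=O | intermediate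
30 | 3‑lithio derivative of 16 | [Li]c1c(OCC[Si](C)(C)C)ncc(c1OCC[Si](C)(C)C)[C@@]1(O[Si](CC)(CC)CC)CC[C@@H](O[Si](CC)(CC)CC)[C@H]2O[C@H]21 | intermediate
31 | pyridin‑3‑yl(decalin‑1‑yl)methanol from 16 and 29 (carbinol epimers) | C[C@H]1C=C[C@H]2CCCC[C@H]2[C@@H]1C(O)c1c(OCC[Si](C)(C)C)ncc(c1OCC[Si](C)(C)C)[C@@]1(O[Si](CC)(CC)CC)CC[C@@H](O[Si](CC)(CC)CC)[C@H]2O[C@H]21 | intermediate
32 | fully protected ketone (3‑decalinoyl derivative of 16) | C[C@H]1C=C[C@H]2CCCC[C@H]2[C@@H]1C(=O)c1c(OCC[Si](C)(C)C)ncc(c1OCC[Si](C)(C)C)[C@@]1(O[Si](CC)(CC)CC)CC[C@@H](O[Si](CC)(CC)CC)[C@H]2O[C@H]21 | intermediate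
33 | N‑deoxyfischerin (1H‑pyridin‑2‑one) | C[C@H]1C=C[C@H]2CCCC[C@H]2[C@@H]1C(=O)c1c(O)c([C@@]2(O)CC[C@@H](O)[C@H]3O[C@H]32)c[nH]c1=O | intermediate
34 | tetrakis(trimethylsilyl) derivative of 33 (2‑O, 4‑O, C1′‑O, C4′‑O) | C[C@H]1C=C[C@H]2CCCC[C@H]2[C@@H]1C(=O)c1c(O[Si](C)(C)C)ncc(c1O[Si](C)(C)C)[C@@]1(O[Si](C)(C)C)CC[C@@H](O[Si](C)(C)C)[C@H]2O[C@H]21 | intermediate
35 | fischerin | C[C@H]1C=C[C@H]2CCCC[C@H]2[C@@H]1C(=O)c1c(O)c([C@@]2(O)CC[C@@H](O)[C@H]3O[C@H]32)cn(O)c1=O | target

Total step count: 23.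
Longest linear sequence: 14 steps (1–4, 6–11, 20–23, from L‑arabinose); the decalin branch (12–19) joins at step 20.

Steps most likely to fail

Step 8 (key step). The ketyl may simply be reduced to the alcohol at either carbonyl, or the ring may close through an unchelated transition state and give a trans‑diol or the diol cis to O3′. The fallback replaces reductive coupling by metathesis and dihydroxylation; it sets out from 11 and comes back at 12. Both carbonyls of 11 are methylenated with excess Ph3P=CH2 (THF, −78 → 0 °C) to give the diene (4R,5S)‑4‑(3‑arylbut‑3‑enyl)‑2,2‑dimethyl‑5‑vinyl‑1,3‑dioxolane F1. Ring‑closing metathesis with a second‑generation ruthenium carbene catalyst (CH2Cl2, 40 °C) gives the 1‑arylcyclohexene acetonide F2. Catalytic OsO4 with NMO then adds both hydroxyls to the face opposite the cis‑fused acetonide and gives 12.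

Step 23. The peroxomolybdenum reagent may transfer oxygen to the decalin C3=C4 alkene, or N‑oxidation of the hindered silyloxypyridine may stall. The fallback makes the N–O bond before the alkene is present; it sets out from 16 and comes back at 35. C3 lithiation of 16 (n‑BuLi) and an iodine quench give the 3‑iodopyridine F3. mCPBA (CH2Cl2, NaHCO3) gives the pyridine N‑oxide F4. Iodine–magnesium exchange (i‑PrMgCl·LiCl, THF, −40 °C) and addition to 29 give the carbinol N‑oxide F5. Dess–Martin oxidation gives the ketone N‑oxide F6. TBAF then removes all four silicon groups, and the 2‑silylethoxy N‑oxide collapses directly to the 1‑hydroxy‑2‑pyridone 35.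

Step 15. The activated C4 alcohol may eliminate toward C4a (followed by aromatisation of ring A), or the Mitsunobu substitution of the concave‑face alcohol may be too slow. The fallback uses reductive cleavage instead of a sigmatropic transposition; it sets out from 21 and comes back at 24. Acetylation (Ac2O, pyridine, DMAP) gives the γ‑acetoxy enone F7. SmI2 in THF–MeOH at −78 °C cleaves the C4–O bond to the samarium dienolate, and kinetic protonation at C2 from the convex face gives 24.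

Further compounds
F1 | step 8 | (4R,5S)‑4‑(3‑{4,6‑bis[2‑(trimethylsilyl)ethoxy]pyridin‑3‑yl}but‑3‑en‑1‑yl)‑5‑ethenyl‑2,2‑dimethyl‑1,3‑dioxolane | C=C(CC[C@H]1OC(C)(C)O[C@H]1C=C)c1cnc(OCC[Si](C)(C)C)cc1OCC[Si](C)(C)C
F2 | step 8 | 1‑aryl‑3,4‑O‑isopropylidenecyclohex‑1‑ene‑3,4‑diol (1′,2′‑dehydro‑dideoxy analogue of 12) | C[Si](C)(C)CCOc1cc(OCC[Si](C)(C)C)c(cn1)C1=C[C@@H]2OC(C)(C)O[C@@H]2CC1
F3 | step 23 | 3‑iodo derivative of 16 | Ic1c(OCC[Si](C)(C)C)ncc(c1OCC[Si](C)(C)C)[C@@]1(O[Si](CC)(CC)CC)CC[C@@H](O[Si](CC)(CC)CC)[C@H]2O[C@H]21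
F4 | step 23 | N‑oxide of F3 | Ic1c(OCC[Si](C)(C)C)[n+]([O-])cc(c1OCC[Si](C)(C)C)[C@@]1(O[Si](CC)(CC)CC)CC[C@@H](O[Si](CC)(CC)CC)[C@H]2O[C@H]21
F5 | step 23 | N‑oxide of carbinol 31 (carbinol epimers) | C[C@H]1C=C[C@H]2CCCC[C@H]2[C@@H]1C(O)c1c(OCC[Si](C)(C)C)[n+]([O-])cc(c1OCC[Si](C)(C)C)[C@@]1(O[Si](CC)(CC)CC)CC[C@@H](O[Si](CC)(CC)CC)[C@H]2O[C@H]21
F6 | step 23 | N‑oxide of ketone 32 | C[C@H]1C=C[C@H]2CCCC[C@H]2[C@@H]1C(=O)c1c(OCC[Si](C)(C)C)[n+]([O-])cc(c1OCC[Si](C)(C)C)[C@@]1(O[Si](CC)(CC)CC)CC[C@@H](O[Si](CC)(CC)CC)[C@H]2O[C@H]21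
F7 | step 15 | 4‑O‑acetate of 21 | CC1=C[C@@H](OC(C)=O)[C@H]2CCCC[C@H]2C1=O
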